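## Retrosynthetic overview
1. The C2–phenyl bond is made last. A Rh(I)-catalysed enantioselective 1,4-addition of PhB(OH)2 to the fully deprotected 6-benzylated 5,7-dihydroxychromone sets 2S in the final step. No chalcone/oxa-Michael closure and no benzylation of pinocembrin is used.
2. All O-methyl groups are removed one step earlier, on the flat chromone, which has no stereocentre to racemise.
3. The pyranone is the only ring built. It comes from an o-hydroxyacetophenone (Houben–Hoesch) plus one carbon from DMF-DMA; the three benzene rings are bought.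
4. The C6/C8 regiochemistry problem is removed by symmetry. 4-(2,3-Dimethoxybenzyl)-3,5-dimethoxyphenol has one free OH and two equivalent ortho C–H positions.
5. The diarylmethane comes from 3-lithioveratrole (directed ortho-metalation) and 4-hydroxy-2,6-dimethoxybenzaldehyde, followed by ionic reduction.

Assumption: 2 and both ligand antipodes are purchasable. The (S)-ligand is matched to the 2S product by the quadrant model that gives (S)-3-phenylcyclohexanone with (S)-biaryl diphosphines (same spatial face = C2-Re of the chromone). The antipode is used if the measured sign disagrees.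

## Route

Step 1
Reactants: 1 1,2-dimethoxybenzene (veratrole); 2 4-hydroxy-2,6-dimethoxybenzaldehyde
Product: 4 4-[(2,3-dimethoxyphenyl)(hydroxy)methyl]-3,5-dimethoxyphenol (racemic; used crude), via 2,3-dimethoxyphenyllithium 3 (not isolated)
Conditions: 1 (2.6 equiv), n-BuLi (2.5 equiv), TMEDA, THF, 0 °C to rt, 2 h; then 2 (1.0 equiv), THF, −78 °C to rt; sat. aq NH4Cl
Reagents that add atoms: none
Why: Directed ortho-metalation lithiates veratrole only at C3, which gives the 2,3-dioxygenated pattern that electrophilic chemistry cannot; one equivalent of 3 deprotonates the phenol and the next adds 1,2 to the aldehyde, helped by Li+ chelation to the flanking OMe groups, and the racemic carbinol centre is erased in step 2.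

Step 2
Reactants: 4 4-[(2,3-dimethoxyphenyl)(hydroxy)methyl]-3,5-dimethoxyphenol
Product: 5 4-(2,3-dimethoxybenzyl)-3,5-dimethoxyphenol
Conditions: Et3SiH (5 equiv), TFA (10 equiv), CH2Cl2, −20 to 0 °C (4 added slowly to the silane/acid)
Reagents that add atoms: none
Why: Ionic hydrogenation (Kursanov–Parnes): TFA ionises the strongly activated benzhydrol to a protonated para-quinone-methide cation, and the excess silane delivers hydride before another arene can attack; the phenol and methyl ethers are inert.

Step 3
Reactants: 5 4-(2,3-dimethoxybenzyl)-3,5-dimethoxyphenol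
Product: 7 1-[3-(2,3-dimethoxybenzyl)-6-hydroxy-2,4-dimethoxyphenyl]ethan-1-one, via ketiminium chloride 6 (not isolated)
Conditions: MeCN (5 equiv), ZnCl2 (1 equiv), HCl (g), Et2O, 0 °C, 16 h; decant; H2O, reflux, 1 h
Reagents that add atoms: acetonitrile CC#N; water O
Why: Houben–Hoesch acylation attacks only phloroglucinol-level arenes, so the veratrole ring is untouched; the para position is blocked and the two ortho positions are equivalent, so one regioisomer forms, with the acetyl group next to the only free OH.

Step 4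
Reactants: 7 1-[3-(2,3-dimethoxybenzyl)-6-hydroxy-2,4-dimethoxyphenyl]ethan-1-one
Product: 9 6-(2,3-dimethoxybenzyl)-5,7-dimethoxy-4H-chromen-4-one, via enaminone 8 (not isolated)
Conditions: DMF-DMA (3 equiv), toluene, 100 °C, 3 h; evaporate; conc. HCl, CH2Cl2, 40 °C, 1 h
Reagents that add atoms: N,N-dimethylformamide dimethyl acetal COC(OC)N(C)C
Why: Enaminone chromone synthesis: the acetyl CH3 condenses with DMF-DMA, and acid then drives addition–elimination of the single free phenol on the β-carbon with loss of Me2NH, so the ring oxygen must be the one para to the benzyl-bearing carbon (6-benzyl, not 8-benzyl).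

Step 5
Reactants: 9 6-(2,3-dimethoxybenzyl)-5,7-dimethoxy-4H-chromen-4-one
Product: 10 6-(2,3-dihydroxybenzyl)-5,7-dihydroxy-4H-chromen-4-one
Conditions: BBr3 (8 equiv), CH2Cl2, −78 °C to rt, 16 h; ice/H2O
Reagents that add atoms: none
Why: Lewis-acid aryl methyl ether cleavage: the 5-OMe is chelation-assisted, the 7-OMe is twisted out of plane by the ortho benzyl group, and the veratrole ethers cleave fast; it is done here because the aromatic pyranone has no stereocentre to lose.

Step 6
Reactants: 10 6-(2,3-dihydroxybenzyl)-5,7-dihydroxy-4H-chromen-4-one; 11 phenylboronic acid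
Product: 14 (2S)-6-(2,3-dihydroxybenzyl)-5,7-dihydroxy-2-phenyl-2,3-dihydro-4H-chromen-4-one, via chromone catechol boronate 12 (not isolated), via flavanone catechol boronate 13 (not isolated)
Conditions: 11 (4 equiv), degassed 1,4-dioxane, N2, rt, 30 min; then [Rh(OH)((S)-MeO-F12-BIPHEP)]2 (2.5 mol %), 40 °C, 12 h; then THF/0.5 M aq citric acid, rt
Reagents that add atoms: none
Why: Proposed new method: a Hayashi–Miyaura asymmetric 1,4-addition run on an unprotected tetraphenol, in which excess 11 first ties up the chelating catechol as the five-membered boronate 12 and releases the water needed for turnover, Rh–OH transmetalates to Rh–Ph, enantio-determining syn-carborhodation delivers phenyl to the C2-Re face left open by the (S)-diphosphine (2S), the oxa-π-allyl Rh enolate is protonated by water or phenol (phenols are established proton sources in Rh conjugate additions), the 5-OH···O=C hydrogen bond activates the enone, and mild acid hydrolysis of 13 frees the catechol without touching C2 (no base, and no 4'-OH to assist ring opening); the closest known reaction type is the Rh/electron-poor diphosphine or Rh/diene 1,4-addition of arylboronic acids to O-protected chromones, which gives flavanones in very high ee.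

## Compound list
1 | 1,2-dimethoxybenzene (veratrole) | COc1ccccc1OC | starting material
2 | 4-hydroxy-2,6-dimethoxybenzaldehyde | COc1cc(O)cc(OC)c1C=O | starting material
3 | 2,3-dimethoxyphenyllithium | [Li]c1cccc(OC)c1OC | intermediate
4 | 4-[(2,3-dimethoxyphenyl)(hydroxy)methyl]-3,5-dimethoxyphenol (racemic) | COc1cc(O)cc(OC)c1C(O)c1cccc(OC)c1OC | intermediate
5 | 4-(2,3-dimethoxybenzyl)-3,5-dimethoxyphenol | COc1cc(O)cc(OC)c1Cc1cccc(OC)c1OC | intermediate
6 | 1-[3-(2,3-dimethoxybenzyl)-6-hydroxy-2,4-dimethoxyphenyl]ethan-1-iminium chloride | CC(=[NH2+])c1c(O)cc(OC)c(Cc2cccc(OC)c2OC)c1OC.[Cl-] | intermediate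
7 | 1-[3-(2,3-dimethoxybenzyl)-6-hydroxy-2,4-dimethoxyphenyl]ethan-1-one | CC(=O)c1c(O)cc(OC)c(Cc2cccc(OC)c2OC)c1OC | intermediate
8 | (E)-1-[3-(2,3-dimethoxybenzyl)-6-hydroxy-2,4-dimethoxyphenyl]-3-(dimethylamino)prop-2-en-1-one | CN(C)/C=C/C(=O)c1c(O)cc(OC)c(Cc2cccc(OC)c2OC)c1OC | intermediate
9 | 6-(2,3-dimethoxybenzyl)-5,7-dimethoxy-4H-chromen-4-one | COc1cc2occc(=O)c2c(OC)c1Cc1cccc(OC)c1OC | intermediate
10 | 6-(2,3-dihydroxybenzyl)-5,7-dihydroxy-4H-chromen-4-one | O=c1ccoc2cc(O)c(Cc3cccc(O)c3O)c(O)c12 | intermediate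
11 | phenylboronic acid | OB(O)c1ccccc1 | starting material
12 | 5,7-dihydroxy-6-[(2-phenyl-1,3,2-benzodioxaborol-4-yl)methyl]-4H-chromen-4-one | O=c1ccoc2cc(O)c(Cc3cccc4OB(c5ccccc5)Oc34)c(O)c12 | intermediate
13 | (2S)-5,7-dihydroxy-2-phenyl-6-[(2-phenyl-1,3,2-benzodioxaborol-4-yl)methyl]-2,3-dihydro-4H-chromen-4-one | O=C1C[C@@H](c2ccccc2)Oc2cc(O)c(Cc3cccc4OB(c5ccccc5)Oc34)c(O)c21 | intermediate
14 | (2S)-6-(2,3-dihydroxybenzyl)-5,7-dihydroxy-2-phenyl-2,3-dihydro-4H-chromen-4-one | O=C1C[C@@H](c2ccccc2)Oc2cc(O)c(Cc3cccc(O)c3O)c(O)c21 | target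

## Step count and risks
Total step count: 6. Longest linear sequence: 6 steps (1 or 2 to 14).

**Step 6 (most risky).** Free phenols or the catechol may slow or poison the Rh catalyst, or the ee may erode.
- The fallback sets out from 10 and returns at 14, using a protect–add–deprotect strategy.
- 10 is perbenzylated (BnBr, K2CO3, DMF, 60 °C) to 5,7-bis(benzyloxy)-6-[2,3-bis(benzyloxy)benzyl]-4H-chromen-4-one F1.
- This phenol-free chromone undergoes the precedented Rh/(S)-diphosphine 1,4-addition of 11 (toluene with a little water, rt). The product is (2S)-5,7-bis(benzyloxy)-6-[2,3-bis(benzyloxy)benzyl]-2-phenyl-2,3-dihydro-4H-chromen-4-one F2.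
- Neutral hydrogenolysis (H2 1 atm, Pd/C, EtOAc/MeOH), stopped at full debenzylation to spare the C2–O bond, gives 14.

**Step 1.** The lithium phenoxide of 2 is a deactivated, poorly soluble aldehyde, and 4 is labile.
- The fallback sets out from 2 and returns at 5. It skips 3, 4 and step 2 by a metal-free reductive coupling.
- 2 is condensed with TsNHNH2 (MeOH, 60 °C) to N'-(4-hydroxy-2,6-dimethoxybenzylidene)-4-methylbenzenesulfonohydrazide F3.
- Heating F3 with commercial 2,3-dimethoxyphenylboronic acid and K2CO3 in dioxane at 110 °C (Barluenga–Valdés coupling) generates 4-(diazomethyl)-3,5-dimethoxyphenol F4.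
- F4 is captured by the boronic acid with a 1,2-aryl shift to give [(2,3-dimethoxyphenyl)(4-hydroxy-2,6-dimethoxyphenyl)methyl]boronic acid F5. In-situ protodeboronation of F5 gives 5.

**Step 3.** The Hoesch reaction may stall at an O-imidate, or the strong acid may damage the electron-rich diarylmethane.
- The fallback sets out from 5 and returns at 9. It builds the ring oxygen-first and skips 6, 7 and 8.
- The single free OH of 5 adds to ethyl propiolate (DABCO cat., CH2Cl2, rt, oxa-Michael) to give ethyl (E)-3-[4-(2,3-dimethoxybenzyl)-3,5-dimethoxyphenoxy]acrylate F6.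
- LiOH in THF/H2O gives (E)-3-[4-(2,3-dimethoxybenzyl)-3,5-dimethoxyphenoxy]acrylic acid F7.
- Eaton's reagent (rt to 50 °C) isomerises the enol-ether double bond through its protonated oxocarbenium form. It then closes the pyranone by intramolecular Friedel–Crafts acylation at either of the two equivalent ortho carbons, giving 9.

Further compounds
F1 | step 6 | 5,7-bis(benzyloxy)-6-[2,3-bis(benzyloxy)benzyl]-4H-chromen-4-one | O=c1ccoc2cc(OCc3ccccc3)c(Cc3cccc(OCc4ccccc4)c3OCc3ccccc3)c(OCc3ccccc3)c12
F2 | step 6 | (2S)-5,7-bis(benzyloxy)-6-[2,3-bis(benzyloxy)benzyl]-2-phenyl-2,3-dihydro-4H-chromen-4-one | O=C1C[C@@H](c2ccccc2)Oc2cc(OCc3ccccc3)c(Cc3cccc(OCc4ccccc4)c3OCc3ccccc3)c(OCc3ccccc3)c21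
F3 | step 1 | N'-(4-hydroxy-2,6-dimethoxybenzylidene)-4-methylbenzenesulfonohydrazide | COc1cc(O)cc(OC)c1/C=N/NS(=O)(=O)c1ccc(C)cc1
F4 | step 1 | 4-(diazomethyl)-3,5-dimethoxyphenol | COc1cc(O)cc(OC)c1C=[N+]=[N-]
F5 | step 1 | [(2,3-dimethoxyphenyl)(4-hydroxy-2,6-dimethoxyphenyl)methyl]boronic acid | COc1cc(O)cc(OC)c1C(B(O)O)c1cccc(OC)c1OC
F6 | step 3 | ethyl (E)-3-[4-(2,3-dimethoxybenzyl)-3,5-dimethoxyphenoxy]acrylate | CCOC(=O)/C=C/Oc1cc(OC)c(Cc2cccc(OC)c2OC)c(OC)c1
F7 | step 3 | (E)-3-[4-(2,3-dimethoxybenzyl)-3,5-dimethoxyphenoxy]acrylic acid | OC(=O)/C=C/Oc1cc(OC)c(Cc2cccc(OC)c2OC)c(OC)c1
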